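**Retrosynthetic overview**

1. Hopeafuran is a 2-arylbenzofuran (benzo ring B) whose furan C3 is bonded to the resorcinol ring A and whose C4 is joined to the ortho carbon of ring A through C(=O)–CH(4-hydroxyphenyl), forming the seven-membered ring. End game: benzyl ethers off by hydrogenolysis and the ketone from the carbinol by Dess–Martin oxidation, so the (S) α-aryl centre never meets base as a ketone.
2. Key disconnection: the C3–ring A biaryl bond together with the furan O–C2 bond, both made in one palladium cascade from an o-alkynylphenol that carries the ring A aryl bromide. The enabling feature is that C3 is the alkyne carbon peri to C4, whose two-carbon bridge holds the arylpalladium over that carbon on the side opposite the phenol oxygen; anti-oxypalladation then gives an eight-membered palladacycle that reductively eliminates to the seven-membered ring.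
3. The cascade precursor is a 1,2,2-triarylethanol, made by anti Friedel–Crafts opening of an (S,S)-stilbene oxide (Shi epoxidation) with 1-bromo-3,5-bis(benzyloxy)benzene, followed by Sonogashira coupling at the ring B aryl iodide.
4. Order of ring formation: rings A and B and both 4-oxygenated phenyl groups come from commercial arenes; the furan ring and the seven-membered ring are formed together in step 10.

Key step: step 10

Remark: the target stereocentre is read as (S); being α to the ketone and doubly benzylic it is taken as base-labile once the ketone exists, so it is set and carried at the carbinol oxidation level, and 1-bromo-3,5-bis(benzyloxy)benzene and 1-(benzyloxy)-4-ethynylbenzene are taken as catalogue compounds.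

**Route**

Step 1
Reactants: 1 3,5-dihydroxybenzaldehyde
Product: 2 3,5-bis(triisopropylsilyloxy)benzaldehyde
Conditions: TIPSCl, imidazole, DMF, rt
Reagents that add atoms: triisopropylsilyl chloride, CC(C)[Si](Cl)(C(C)C)C(C)C
Why: Imidazole-promoted silyl ether formation masks both phenols through the basic and oxidative steps and leaves them removable by fluoride in the presence of benzyl ethers.

Step 2
Reactants: 2 3,5-bis(triisopropylsilyloxy)benzaldehyde
Product: 3 2-iodo-3,5-bis(triisopropylsilyloxy)benzaldehyde
Conditions: NIS (1.05 equiv), TFA (cat.), MeCN, 0 °C to rt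
Reagents that add atoms: N-iodosuccinimide, O=C1CCC(=O)N1I
Why: Electrophilic aromatic iodination should go to C2, which is ortho and para to the two silyloxy donors, because C4 between the two bulky silyloxy groups is blocked, as in the halogenation of 3,5-dialkoxybenzaldehydes.

Step 3
Reactants: 4 4-(benzyloxy)benzyl chloride
Product: 5 diethyl [4-(benzyloxy)benzyl]phosphonate
Conditions: P(OEt)3, neat, 140 °C
Reagents that add atoms: triethyl phosphite, CCOP(OCC)OCC
Why: Michaelis–Arbuzov reaction of a reactive benzylic chloride.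

Step 4
Reactants: 3 2-iodo-3,5-bis(triisopropylsilyloxy)benzaldehyde; 5 diethyl [4-(benzyloxy)benzyl]phosphonate
Product: 6 (E)-1-[4-(benzyloxy)phenyl]-2-[2-iodo-3,5-bis(triisopropylsilyloxy)phenyl]ethene
Conditions: KOtBu, THF, 0 °C to rt
Reagents that add atoms: none
Why: Horner–Wadsworth–Emmons olefination of an aryl aldehyde with a benzylphosphonate anion should give the (E)-stilbene; no stereocentre is formed.

Step 5
Reactants: 6 (E)-1-[4-(benzyloxy)phenyl]-2-[2-iodo-3,5-bis(triisopropylsilyloxy)phenyl]ethene
Product: 7 (2S,3S)-2-[4-(benzyloxy)phenyl]-3-[2-iodo-3,5-bis(triisopropylsilyloxy)phenyl]oxirane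
Conditions: ent-Shi ketone (1,2:4,5-di-O-isopropylidene-β-L-erythro-2,3-hexodiulo-2,6-pyranose, 30 mol %), 2KHSO5·KHSO4·K2SO4, K2CO3, Bu4NHSO4, MeCN–dimethoxymethane–aq. Na2B4O7 buffer (pH 10.5), 0 °C; crude epoxide used directly
Reagents that add atoms: potassium peroxymonosulfate, OOS(=O)(=O)[O-].[K+]
Why: Shi asymmetric epoxidation of an (E)-stilbene by the chiral dioxirane; the L-fructose-derived ketone is the mirror image of the catalyst that gives (R,R)-stilbene oxide, so catalyst control through the spiro transition state should set both epoxide carbons as (S), and the electron-rich alkene should react faster than the aryl iodide.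

Step 6
Reactants: 7 (2S,3S)-2-[4-(benzyloxy)phenyl]-3-[2-iodo-3,5-bis(triisopropylsilyloxy)phenyl]oxirane; 8 1-bromo-3,5-bis(benzyloxy)benzene
Product: 9 (1R,2S)-2-[4-(benzyloxy)phenyl]-2-[2-bromo-4,6-bis(benzyloxy)phenyl]-1-[2-iodo-3,5-bis(triisopropylsilyloxy)phenyl]ethan-1-ol
Conditions: 8 (3 equiv), HFIP–CH2Cl2 (3:1), 0 °C
Reagents that add atoms: none
Why: Friedel–Crafts alkylation of the arene by the hydrogen-bond-activated epoxide: the C–O bond breaks only at the carbon that carries the cation-stabilising 4-(benzyloxy)phenyl group, and arene 8 should attack through C2 (para to one benzyloxy group, not between the two) anti to the leaving oxygen, so this carbon is inverted and becomes the (S) diarylmethine of the target, while the carbinol carbon keeps its oxygen and geometry (its descriptor changes to R only through a priority change).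

Step 7
Reactants: 9 the (1R,2S) alcohol; 10 1-(benzyloxy)-4-ethynylbenzene
Product: 11 (1R,2S)-2-[4-(benzyloxy)phenyl]-2-[2-bromo-4,6-bis(benzyloxy)phenyl]-1-[2-{[4-(benzyloxy)phenyl]ethynyl}-3,5-bis(triisopropylsilyloxy)phenyl]ethan-1-ol
Conditions: PdCl2(PPh3)2 (5 mol %), CuI (10 mol %), Et3N–THF (degassed), 45 °C
Reagents that add atoms: none
Why: Sonogashira coupling in which the aryl iodide should react selectively over the electron-rich, ortho-substituted aryl bromide of ring A; the alkyne is brought in only now so that it cannot trap the benzylic cation of step 6.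

Step 8
Reactants: 11 the alkynyl alcohol
Product: 12 tert-butyldimethylsilyl ether of 11 ((1R,2S) retained)
Conditions: TBSOTf, 2,6-lutidine, CH2Cl2, 0 °C to rt
Reagents that add atoms: tert-butyldimethylsilyl triflate, CC(C)(C)[Si](C)(C)OS(=O)(=O)C(F)(F)F
Why: Silyl triflate silylation of the hindered secondary alcohol removes the alkoxide that could bind palladium (β-hydride elimination) or add to the alkyne in the key step.

Step 9
Reactants: 12 the bis(triisopropylsilyl) aryl ether
Product: 13 5-[(1R,2S)-2-[4-(benzyloxy)phenyl]-2-[2-bromo-4,6-bis(benzyloxy)phenyl]-1-(tert-butyldimethylsilyloxy)ethyl]-4-{[4-(benzyloxy)phenyl]ethynyl}benzene-1,3-diol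
Conditions: Bu4NF (2.2 equiv), AcOH (2.2 equiv), THF, 0 °C
Reagents that add atoms: none
Why: Fluoride desilylation of aryl silyl ethers is much faster than that of the hindered secondary alkyl silyl ether, and the acetic acid buffer should prevent base-induced cyclisation of the o-alkynylphenol.

Step 10
Reactants: 13 the o-alkynylresorcinol aryl bromide
Product: 15 6-O-benzyl ether of the cyclised phenol (penta-O-benzyl O-TBS trans-alcohol of the hopeafuran skeleton; (R)-carbinol and (S)-diarylmethine), via cyclised 6-hydroxybenzofuran 14 (not isolated)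
Conditions: Pd2(dba)3 (5 mol %), XPhos (12 mol %), K2CO3 (4 equiv), DMF (degassed), 80 °C; then BnBr, rt
Reagents that add atoms: benzyl bromide, BrCc1ccccc1
Why: Zerovalent palladium inserts into the ring A C–Br bond and the arylpalladium bromide (divalent palladium), held by the CH(OTBS)–CH(aryl) bridge beside the alkyne carbon that becomes C3, activates the alkyne from the side away from the ortho phenoxide, which adds to the distal alkyne carbon (anti-oxypalladation) to give an eight-membered aryl(benzofuran-3-yl)palladium species whose C–C reductive elimination forms the C3–ring A bond; benzyl bromide then caps the one phenoxide left. The closest known reaction type is the Cacchi-type annulative arylation of o-alkynylphenols with aryl halides (oxypalladation–reductive elimination), used here intramolecularly, and the alternative order of events (5-endo cycloisomerisation, then intramolecular direct arylation at benzofuran C3) leads to the same product. The furan ring closes by 5-endo-dig O-attack on the palladium-bound alkyne and the seven-membered ring closes by reductive elimination from the eight-membered palladacycle. No stereocentre is formed, and the two existing ones, which carry no acidic hydrogen at the silyl ether oxidation level, should pass unchanged. The step needs alkyne capture of the arylpalladium to beat protodebromination, β-hydride elimination from a palladium alkoxide, enolate O-arylation and C–H arylation of the geminal 4-(benzyloxy)phenyl ring to a fluorene; the silyl-protected carbinol (no alkoxide, no ketone), the carboxylate-free base at moderate temperature and the peri placement of the alkyne secure this.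

Step 11
Reactants: 15 the cyclised silyl ether
Product: 16 penta-O-benzyl trans-alcohol of the hopeafuran skeleton ((R)-carbinol, (S)-diarylmethine)
Conditions: Bu4NF, THF, rt to 45 °C
Reagents that add atoms: none
Why: Fluoride cleavage of the alkyl silyl ether; at the alcohol oxidation level no centre is epimerisable by the basic fluoride.

Step 12
Reactants: 16 the trans-alcohol
Product: 17 (S)-penta-O-benzylhopeafuran
Conditions: Dess–Martin periodinane, CH2Cl2, 0 °C to rt
Reagents that add atoms: none
Why: Dess–Martin oxidation converts the secondary benzylic alcohol to the ketone under non-basic conditions, so the (S) α-aryl centre, which becomes enolisable only now, should not be epimerised.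

Step 13
Reactants: 17 (S)-penta-O-benzylhopeafuran
Product: 18 hopeafuran ((S) configuration)
Conditions: H2 (1 atm), 10% Pd/C, EtOAc–MeOH, rt
Reagents that add atoms: none
Why: Catalytic hydrogenolysis of the five aryl benzyl ethers is a neutral deprotection that should leave the hindered aryl ketone and the adjacent (S) centre untouched.

**Compound list**

1 | 3,5-dihydroxybenzaldehyde | O=Cc1cc(O)cc(O)c1 | starting material
2 | 3,5-bis(triisopropylsilyloxy)benzaldehyde | O=Cc1cc(O[Si](C(C)C)(C(C)C)C(C)C)cc(O[Si](C(C)C)(C(C)C)C(C)C)c1 | intermediate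
3 | 2-iodo-3,5-bis(triisopropylsilyloxy)benzaldehyde | O=Cc1cc(O[Si](C(C)C)(C(C)C)C(C)C)cc(O[Si](C(C)C)(C(C)C)C(C)C)c1I | intermediate
4 | 4-(benzyloxy)benzyl chloride | ClCc1ccc(OCc2ccccc2)cc1 | starting material
5 | diethyl [4-(benzyloxy)benzyl]phosphonate | CCOP(=O)(Cc1ccc(OCc2ccccc2)cc1)OCC | intermediate
6 | (E)-1-[4-(benzyloxy)phenyl]-2-[2-iodo-3,5-bis(triisopropylsilyloxy)phenyl]ethene | Ic1c(O[Si](C(C)C)(C(C)C)C(C)C)cc(O[Si](C(C)C)(C(C)C)C(C)C)cc1/C=C/c1ccc(OCc2ccccc2)cc1 | intermediate
7 | (2S,3S)-2-[4-(benzyloxy)phenyl]-3-[2-iodo-3,5-bis(triisopropylsilyloxy)phenyl]oxirane | Ic1c(O[Si](C(C)C)(C(C)C)C(C)C)cc(O[Si](C(C)C)(C(C)C)C(C)C)cc1[C@@H]1O[C@H]1c1ccc(OCc2ccccc2)cc1 | intermediate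
8 | 1-bromo-3,5-bis(benzyloxy)benzene | Brc1cc(OCc2ccccc2)cc(OCc2ccccc2)c1 | starting material
9 | (1R,2S)-2-[4-(benzyloxy)phenyl]-2-[2-bromo-4,6-bis(benzyloxy)phenyl]-1-[2-iodo-3,5-bis(triisopropylsilyloxy)phenyl]ethan-1-ol | O[C@@H](c1cc(O[Si](C(C)C)(C(C)C)C(C)C)cc(O[Si](C(C)C)(C(C)C)C(C)C)c1I)[C@H](c1c(Br)cc(OCc2ccccc2)cc1OCc1ccccc1)c1ccc(OCc2ccccc2)cc1 | intermediate
10 | 1-(benzyloxy)-4-ethynylbenzene | C#Cc1ccc(OCc2ccccc2)cc1 | starting material
11 | (1R,2S)-2-[4-(benzyloxy)phenyl]-2-[2-bromo-4,6-bis(benzyloxy)phenyl]-1-[2-{[4-(benzyloxy)phenyl]ethynyl}-3,5-bis(triisopropylsilyloxy)phenyl]ethan-1-ol | O[C@@H](c1cc(O[Si](C(C)C)(C(C)C)C(C)C)cc(O[Si](C(C)C)(C(C)C)C(C)C)c1C#Cc1ccc(OCc2ccccc2)cc1)[C@H](c1c(Br)cc(OCc2ccccc2)cc1OCc1ccccc1)c1ccc(OCc2ccccc2)cc1 | intermediate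
12 | tert-butyldimethylsilyl ether of 11, (1R,2S) | CC(C)(C)[Si](C)(C)O[C@@H](c1cc(O[Si](C(C)C)(C(C)C)C(C)C)cc(O[Si](C(C)C)(C(C)C)C(C)C)c1C#Cc1ccc(OCc2ccccc2)cc1)[C@H](c1c(Br)cc(OCc2ccccc2)cc1OCc1ccccc1)c1ccc(OCc2ccccc2)cc1 | intermediate
13 | 5-[(1R,2S)-2-[4-(benzyloxy)phenyl]-2-[2-bromo-4,6-bis(benzyloxy)phenyl]-1-(tert-butyldimethylsilyloxy)ethyl]-4-{[4-(benzyloxy)phenyl]ethynyl}benzene-1,3-diol | CC(C)(C)[Si](C)(C)O[C@@H](c1cc(O)cc(O)c1C#Cc1ccc(OCc2ccccc2)cc1)[C@H](c1c(Br)cc(OCc2ccccc2)cc1OCc1ccccc1)c1ccc(OCc2ccccc2)cc1 | intermediate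
14 | cyclised phenol: 2-[4-(benzyloxy)phenyl]benzofuran-6-ol whose C3 is bonded to C1 of a 3,5-bis(benzyloxy)-1,2-phenylene (ring A) and whose C4 carries (R)-CH(OTBS) bonded to (S)-CH[4-(benzyloxy)phenyl] on C2 of ring A | CC(C)(C)[Si](C)(C)O[C@H]1c2cc(O)cc3oc(-c4ccc(OCc5ccccc5)cc4)c(c23)-c2cc(OCc3ccccc3)cc(OCc3ccccc3)c2[C@@H]1c1ccc(OCc2ccccc2)cc1 | intermediate
15 | 6-O-benzyl ether of 14 (penta-O-benzyl O-TBS trans-alcohol; (R)-carbinol, (S)-diarylmethine) | CC(C)(C)[Si](C)(C)O[C@H]1c2cc(OCc3ccccc3)cc3oc(-c4ccc(OCc5ccccc5)cc4)c(c23)-c2cc(OCc3ccccc3)cc(OCc3ccccc3)c2[C@@H]1c1ccc(OCc2ccccc2)cc1 | intermediate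
16 | penta-O-benzyl trans-alcohol of the hopeafuran skeleton ((R)-carbinol, (S)-diarylmethine) | O[C@H]1c2cc(OCc3ccccc3)cc3oc(-c4ccc(OCc5ccccc5)cc4)c(c23)-c2cc(OCc3ccccc3)cc(OCc3ccccc3)c2[C@@H]1c1ccc(OCc2ccccc2)cc1 | intermediate
17 | (S)-penta-O-benzylhopeafuran | O=C1c2cc(OCc3ccccc3)cc3oc(-c4ccc(OCc5ccccc5)cc4)c(c23)-c2cc(OCc3ccccc3)cc(OCc3ccccc3)c2[C@@H]1c1ccc(OCc2ccccc2)cc1 | intermediate
18 | hopeafuran, (S) | O=C1c2cc(O)cc3oc(-c4ccc(O)cc4)c(c23)-c2cc(O)cc(O)c2[C@@H]1c1ccc(O)cc1 | target

**Step count and risks**

Total steps: 13. Longest linear sequence: 12 (steps 1, 2 and 4 to 13, from 3,5-dihydroxybenzaldehyde).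

The three steps most likely to fail, with one fallback each:

First, step 10. Oxidative addition at the hindered, electron-rich C–Br bond may lag behind base-induced cycloisomerisation of the alkynylphenol, after which protodebromination or C–H arylation of the geminal aryl ring could take over. The fallback separates the two ring closures and sets out from 13. Treatment with Cs2CO3 in DMF at 60 °C (5-endo-dig cycloisomerisation) and then BnBr should give, through the 3-unsubstituted benzofuran-6-ol F1 (not isolated), its 6-O-benzyl ether F2. The seven-membered ring is then closed by intramolecular direct C–H arylation at benzofuran C3 through concerted metalation–deprotonation (Pd(OAc)2, PCy3·HBF4, K2CO3, pivalic acid, DMA, 110 °C). The fallback comes back to the route at 15.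

Second, step 6. Ionisation to a free benzylic cation before C–C bond formation would erode the stereochemical fidelity at the diarylmethine carbon; a hydride shift to the deoxybenzoin and attack of the arene through C4 are the other loss channels. Diastereomers of 9 can be separated, but the fallback changes how the stereocentre is set. The material is carried on without regard to its diastereomer ratio, since both carbinol diastereomers converge on the two enantiomers of the ketone, and the fallback sets out from 17 of insufficient enantiomeric purity. Under Noyori–Ikariya asymmetric transfer hydrogenation (RuCl(p-cymene)[(S,S)-TsDPEN], HCO2H–Et3N, DMF, 40 °C) the α-aryl ketone should epimerise while only the (S)-ketone is reduced, from the face that gives the cis (S,S)-alcohol F3 (dynamic kinetic resolution). Dess–Martin oxidation of F3 returns to the route at 17 as a single enantiomer. Should step 6 favour the other diastereomer, the D-fructose-derived ketone would be used in step 5.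

Third, step 13. Over-reduction of the aryl ketone, or incomplete cleavage of five ethers on a poorly soluble polyphenol, may intervene. The fallback replaces reductive cleavage by Lewis-acid dealkylation with a cation scavenger: from 17, BCl3 and pentamethylbenzene in CH2Cl2 at −78 °C should give 18 directly without a base and without hydrogen; no new compound arises on the way (F0).

**Further compounds**

F1 | step 10 | 4-[(1R,2S)-2-[4-(benzyloxy)phenyl]-2-[2-bromo-4,6-bis(benzyloxy)phenyl]-1-(tert-butyldimethylsilyloxy)ethyl]-2-[4-(benzyloxy)phenyl]benzofuran-6-ol | Oc1cc([C@H](O[Si](C)(C)C(C)(C)C)[C@H](c2c(Br)cc(OCc3ccccc3)cc2OCc2ccccc2)c2ccc(OCc3ccccc3)cc2)c2cc(-c3ccc(OCc4ccccc4)cc3)oc2c1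
F2 | step 10 | 6-O-benzyl ether of F1 | C(c1ccccc1)Oc1cc([C@H](O[Si](C)(C)C(C)(C)C)[C@H](c2c(Br)cc(OCc3ccccc3)cc2OCc2ccccc2)c2ccc(OCc3ccccc3)cc2)c2cc(-c3ccc(OCc4ccccc4)cc3)oc2c1
F3 | step 6 | penta-O-benzyl cis-alcohol of the hopeafuran skeleton ((S)-carbinol, (S)-diarylmethine) | O[C@@H]1c2cc(OCc3ccccc3)cc3oc(-c4ccc(OCc5ccccc5)cc4)c(c23)-c2cc(OCc3ccccc3)cc(OCc3ccccc3)c2[C@@H]1c1ccc(OCc2ccccc2)cc1
F0 | step 13 | none | none
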